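**Plan**

1. Retrosynthesis: remove the four MOM ethers; take the C4 ketone back to the carbinol; cut O1–C8a of ring C; cut C2–C3 (aldol condensation); cut the aryl–prenyl, aryl–acetyl and aryl–geranyl bonds.
2. Forward: the ring A ketone comes from two successive ortho-lithiations of 5-fluororesorcinol bis-MOM ether (prenyl between the oxygens, acetyl between F and O). The ring B aldehyde comes from Br/Li exchange and geranylation. A Claisen–Schmidt condensation joins them, and ring C is the only ring that has to be closed.
3. Stereochemistry: the single stereocenter, C2, is set by a copper-catalysed asymmetric conjugate borylation/oxidation of the chalcone; its C–O bond is never broken afterwards. The E-geranyl geometry comes from geranyl bromide.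
4. Feature used in the key step: on ring A, C8a is meta to both oxygen-bearing carbons C5 and C7 and ortho to C4a, whose side chain holds the C2 oxygen five atoms away. A fluorine on C8a can therefore be displaced by the C2 alkoxide through a six-membered transition state, and since only this carbon carries a leaving group, the 6-prenyl (not 8-prenyl) pattern is fixed.
5. Helpers: the fluorine on C8a, and the alcohol oxidation level at C4 so that no enolisable carbonyl is present while base is in the flask. C4 is reoxidised after ring closure, where its two epimers converge.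

Key step: step 9

Remark: the facial sense of the CuCl/Josiphos borylation is assumed to follow that of simple chalcones, with the (R,S)-ligand giving the S boronate; if the substrate answers with the opposite sense, the (S,R)-ligand is used and nothing else changes.

**Step 1**
Reactants: 1 5-fluorobenzene-1,3-diol
Product: 2 1-fluoro-3,5-bis(methoxymethoxy)benzene
Conditions: MOMCl, i-Pr2NEt, CH2Cl2, 0 °C → rt
Reagents that add atoms: chloromethyl methyl ether (MOMCl), COCCl
Why: Williamson-type O-alkylation of both phenols with the reactive α-chloro ether should be clean, and the MOM ethers later direct ortho-lithiation, withstand organolithiums and alkoxides, and leave under mild acid.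

**Step 2**
Reactants: 2 1-fluoro-3,5-bis(methoxymethoxy)benzene; 3 1-bromo-3-methylbut-2-ene (prenyl bromide)
Product: 5 5-fluoro-1,3-bis(methoxymethoxy)-2-(3-methylbut-2-en-1-yl)benzene, via aryllithium 4 (not isolated)
Conditions: n-BuLi, THF, −40 °C; CuI (10 mol %), then 3, −40 °C → rt
Reagents that add atoms: none
Why: Directed ortho-metalation should occur at the C–H flanked by the two MOM ethers, where butyllithium is held by both acetal oxygens (the fluorine is para to this site and cannot compete as a coordinating group), and copper-catalysed SN2 allylation at the primary carbon of prenyl bromide then places the prenyl group between the two oxygens.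

**Step 3**
Reactants: 5 5-fluoro-1,3-bis(methoxymethoxy)-2-(3-methylbut-2-en-1-yl)benzene
Product: 8 1-[6-fluoro-2,4-bis(methoxymethoxy)-3-(3-methylbut-2-en-1-yl)phenyl]ethan-1-one, via aryllithium 6 (not isolated), via hemiaminal alkoxide 7 (not isolated)
Conditions: n-BuLi, TMEDA, THF, −78 °C; MeC(O)N(OMe)Me, −78 → 0 °C; H2O
Reagents that add atoms: N-methoxy-N-methylacetamide, CC(=O)N(C)OC
Why: A second directed ortho-metalation can only take place at one of the two equivalent C–H positions flanked by fluorine and a MOM ether, the ortho-fluoroaryllithium does not lose LiF at −78 °C, and Weinreb amide acylation stops at the chelated tetrahedral adduct so that the methyl ketone appears only on work-up.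

**Step 4**
Reactants: 9 3-bromo-4,5-dihydroxybenzaldehyde
Product: 10 3-bromo-4,5-bis(methoxymethoxy)benzaldehyde
Conditions: MOMCl, i-Pr2NEt, CH2Cl2, 0 °C → rt
Reagents that add atoms: chloromethyl methyl ether (MOMCl), COCCl
Why: Williamson-type O-alkylation of the two catechol hydroxyls should proceed as in step 1 and gives ring B the same protecting group as ring A, so that one final operation frees all four phenols.

**Step 5**
Reactants: 10 3-bromo-4,5-bis(methoxymethoxy)benzaldehyde; 11 (2E)-1-bromo-3,7-dimethylocta-2,6-diene (geranyl bromide)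
Product: 15 3-[(2E)-3,7-dimethylocta-2,6-dien-1-yl]-4,5-bis(methoxymethoxy)benzaldehyde, via bromo aminoalkoxide 12 (not isolated), via lithio aminoalkoxide 13 (not isolated), via geranyl aminoalkoxide 14 (not isolated)
Conditions: LiNC4H8O (lithium morpholide, from morpholine and n-BuLi), THF, −78 °C; n-BuLi, −78 °C; CuI (10 mol %), then 11, −78 → 0 °C; H2O
Reagents that add atoms: none
Why: Addition of lithium morpholide masks the aldehyde in the flask as an α-amino alkoxide that is inert to butyllithium, so bromine–lithium exchange followed by copper-catalysed SN2 allylation with geranyl bromide should install the E-geranyl chain unchanged, and water releases the aldehyde.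

**Step 6**
Reactants: 8 1-[6-fluoro-2,4-bis(methoxymethoxy)-3-(3-methylbut-2-en-1-yl)phenyl]ethan-1-one; 15 3-[(2E)-3,7-dimethylocta-2,6-dien-1-yl]-4,5-bis(methoxymethoxy)benzaldehyde
Product: 16 (2E)-3-{3-[(2E)-3,7-dimethylocta-2,6-dien-1-yl]-4,5-bis(methoxymethoxy)phenyl}-1-[6-fluoro-2,4-bis(methoxymethoxy)-3-(3-methylbut-2-en-1-yl)phenyl]prop-2-en-1-one
Conditions: KOH, EtOH/H2O, rt
Reagents that add atoms: none
Why: Claisen–Schmidt condensation (aldol addition, then E1cB dehydration) of the methyl ketone with the non-enolisable aldehyde should give the E-enone and so forms the C2–C3 bond of the target.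

**Step 7**
Reactants: 16 the chalcone of step 6
Product: 18 (3S)-3-{3-[(2E)-3,7-dimethylocta-2,6-dien-1-yl]-4,5-bis(methoxymethoxy)phenyl}-1-[6-fluoro-2,4-bis(methoxymethoxy)-3-(3-methylbut-2-en-1-yl)phenyl]-3-hydroxypropan-1-one, via boronate 17 (not isolated)
Conditions: CuCl (5 mol %), NaOt-Bu (10 mol %), (R,S)-Josiphos [(R)-1-[(S)-2-(diphenylphosphino)ferrocenyl]ethyldicyclohexylphosphine] (5 mol %), B2pin2, MeOH, THF, rt; then NaBO3·4H2O, THF/H2O, rt
Reagents that add atoms: sodium perborate tetrahydrate, [Na+].[Na+].O[B-]1(O)OO[B-](O)(O)OO1.O.O.O.O.O.O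
Why: Copper-catalysed asymmetric conjugate borylation, in which the boryl–copper complex of the chiral ferrocenyl diphosphine adds to one face of the enone β-carbon only (the isolated trisubstituted alkenes and the aryl fluoride are inert), methanol protonates the copper enolate, and perborate oxidation of the C–B bond with retention gives the S carbinol that becomes C2.

**Step 8**
Reactants: 18 the (3S)-β-hydroxy ketone of step 7
Product: 19 (1RS,3S)-3-{3-[(2E)-3,7-dimethylocta-2,6-dien-1-yl]-4,5-bis(methoxymethoxy)phenyl}-1-[6-fluoro-2,4-bis(methoxymethoxy)-3-(3-methylbut-2-en-1-yl)phenyl]propane-1,3-diol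
Conditions: NaBH4, MeOH, 0 °C → rt
Reagents that add atoms: none
Why: Borohydride reduction takes C4 to the alcohol level so that no enolisable carbonyl is present in the basic ring closure; the new carbinol center forms without control and both epimers are carried on because step 10 removes it.

**Step 9**
Reactants: 19 the (1RS,3S)-diol of step 8
Product: 20 (2S,4RS)-2-{3-[(2E)-3,7-dimethylocta-2,6-dien-1-yl]-4,5-bis(methoxymethoxy)phenyl}-5,7-bis(methoxymethoxy)-6-(3-methylbut-2-en-1-yl)-3,4-dihydro-2H-chromen-4-ol
Conditions: KOt-Bu (2.2 equiv), THF (dilute), 0 → 60 °C; H2O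
Reagents that add atoms: none
Why: The potassium alkoxide at C2 attacks C8a of ring A and fluoride leaves from the anionic σ-adduct (addition–elimination), which forms the O1–C8a bond. The closest known reaction type is the intramolecular nucleophilic aromatic substitution of an alkoxide on an aryl fluoride that has no conjugating acceptor, as used to make chromans; here it is helped because the oxygens on C5 and C7 are both meta to C8a, so they withdraw through the σ-framework but cannot donate to the carbon under attack. Ring C closes in the 6-exo-trig mode, whereas the C4 alkoxide could reach C8a only through a four-membered ring and stays a spectator. No stereocenter is formed; the C2–O bond is not broken and, with C4 at the alcohol level, neither retro-aldol cleavage of the substrate nor enolate-driven opening of the product is possible, so the S configuration from step 7 is carried through and both C4 epimers react alike. The step needs site selectivity, which the single fluorine on ring A secures (the new oxygen can only end up para to the prenyl group, hence the 6-prenyl flavan), and chemoselectivity against base-induced migration of the side-chain double bonds into conjugation, which the ethereal medium without dipolar cosolvent is meant to secure.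

**Step 10**
Reactants: 20 the (2S,4RS)-flavan-4-ol of step 9
Product: 21 (2S)-2-{3-[(2E)-3,7-dimethylocta-2,6-dien-1-yl]-4,5-bis(methoxymethoxy)phenyl}-5,7-bis(methoxymethoxy)-6-(3-methylbut-2-en-1-yl)-2,3-dihydro-4H-chromen-4-one
Conditions: Dess–Martin periodinane, pyridine, CH2Cl2, 0 °C → rt
Reagents that add atoms: none
Why: Dess–Martin oxidation of the benzylic secondary alcohol under buffered, non-basic conditions should return the C4 ketone from both epimers (the point where the C4 mixture converges) without touching the alkenes, the MOM ethers or the base-sensitive C2 center.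

**Step 11**
Reactants: 21 the (2S)-tetra-MOM flavanone of step 10
Product: 22 (2S)-2-{3-[(2E)-3,7-dimethylocta-2,6-dien-1-yl]-4,5-dihydroxyphenyl}-5,7-dihydroxy-6-(3-methylbut-2-en-1-yl)-2,3-dihydro-4H-chromen-4-one
Conditions: 3 M aq. HCl, MeOH, 40 °C
Reagents that add atoms: none
Why: Acid-catalysed acetal cleavage (transacetalisation to methanol) should remove the four MOM ethers, the one next to the carbonyl first, in the way that is usual for MOM-protected prenylated flavanones, and no base is present that could open ring C and racemise C2.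

**Compound list**

1 | 5-fluorobenzene-1,3-diol | Oc1cc(O)cc(F)c1 | starting material
2 | 1-fluoro-3,5-bis(methoxymethoxy)benzene | COCOc1cc(F)cc(OCOC)c1 | intermediate
3 | 1-bromo-3-methylbut-2-ene (prenyl bromide) | CC(C)=CCBr | starting material
4 | [4-fluoro-2,6-bis(methoxymethoxy)phenyl]lithium (not isolated) | [Li]c1c(OCOC)cc(F)cc1OCOC | intermediate
5 | 5-fluoro-1,3-bis(methoxymethoxy)-2-(3-methylbut-2-en-1-yl)benzene | COCOc1cc(F)cc(OCOC)c1CC=C(C)C | intermediate
6 | [6-fluoro-2,4-bis(methoxymethoxy)-3-(3-methylbut-2-en-1-yl)phenyl]lithium (not isolated) | [Li]c1c(F)cc(OCOC)c(CC=C(C)C)c1OCOC | intermediate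
7 | lithium 1-[6-fluoro-2,4-bis(methoxymethoxy)-3-(3-methylbut-2-en-1-yl)phenyl]-1-[methoxy(methyl)amino]ethan-1-olate (racemic, not isolated) | [Li]OC(C)(N(C)OC)c1c(F)cc(OCOC)c(CC=C(C)C)c1OCOC | intermediate
8 | 1-[6-fluoro-2,4-bis(methoxymethoxy)-3-(3-methylbut-2-en-1-yl)phenyl]ethan-1-one | CC(=O)c1c(F)cc(OCOC)c(CC=C(C)C)c1OCOC | intermediate
9 | 3-bromo-4,5-dihydroxybenzaldehyde | O=Cc1cc(O)c(O)c(Br)c1 | starting material
10 | 3-bromo-4,5-bis(methoxymethoxy)benzaldehyde | O=Cc1cc(OCOC)c(OCOC)c(Br)c1 | intermediate
11 | (2E)-1-bromo-3,7-dimethylocta-2,6-diene (geranyl bromide) | CC(C)=CCC/C(C)=C/CBr | starting material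
12 | lithium [3-bromo-4,5-bis(methoxymethoxy)phenyl](morpholin-4-yl)methanolate (racemic, not isolated) | [Li]OC(N1CCOCC1)c1cc(OCOC)c(OCOC)c(Br)c1 | intermediate
13 | lithium [3-lithio-4,5-bis(methoxymethoxy)phenyl](morpholin-4-yl)methanolate (racemic, not isolated) | [Li]OC(N1CCOCC1)c1cc(OCOC)c(OCOC)c([Li])c1 | intermediate
14 | lithium {3-[(2E)-3,7-dimethylocta-2,6-dien-1-yl]-4,5-bis(methoxymethoxy)phenyl}(morpholin-4-yl)methanolate (racemic, not isolated) | [Li]OC(N1CCOCC1)c1cc(OCOC)c(OCOC)c(C/C=C(\C)CCC=C(C)C)c1 | intermediate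
15 | 3-[(2E)-3,7-dimethylocta-2,6-dien-1-yl]-4,5-bis(methoxymethoxy)benzaldehyde | O=Cc1cc(OCOC)c(OCOC)c(C/C=C(\C)CCC=C(C)C)c1 | intermediate
16 | (2E)-3-{3-[(2E)-3,7-dimethylocta-2,6-dien-1-yl]-4,5-bis(methoxymethoxy)phenyl}-1-[6-fluoro-2,4-bis(methoxymethoxy)-3-(3-methylbut-2-en-1-yl)phenyl]prop-2-en-1-one | O=C(/C=C/c1cc(OCOC)c(OCOC)c(C/C=C(\C)CCC=C(C)C)c1)c1c(F)cc(OCOC)c(CC=C(C)C)c1OCOC | intermediate
17 | (3S)-3-{3-[(2E)-3,7-dimethylocta-2,6-dien-1-yl]-4,5-bis(methoxymethoxy)phenyl}-1-[6-fluoro-2,4-bis(methoxymethoxy)-3-(3-methylbut-2-en-1-yl)phenyl]-3-(4,4,5,5-tetramethyl-1,3,2-dioxaborolan-2-yl)propan-1-one (not isolated) | O=C(C[C@H](B1OC(C)(C)C(C)(C)O1)c1cc(OCOC)c(OCOC)c(C/C=C(\C)CCC=C(C)C)c1)c1c(F)cc(OCOC)c(CC=C(C)C)c1OCOC | intermediate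
18 | (3S)-3-{3-[(2E)-3,7-dimethylocta-2,6-dien-1-yl]-4,5-bis(methoxymethoxy)phenyl}-1-[6-fluoro-2,4-bis(methoxymethoxy)-3-(3-methylbut-2-en-1-yl)phenyl]-3-hydroxypropan-1-one | O=C(C[C@H](O)c1cc(OCOC)c(OCOC)c(C/C=C(\C)CCC=C(C)C)c1)c1c(F)cc(OCOC)c(CC=C(C)C)c1OCOC | intermediate
19 | (1RS,3S)-3-{3-[(2E)-3,7-dimethylocta-2,6-dien-1-yl]-4,5-bis(methoxymethoxy)phenyl}-1-[6-fluoro-2,4-bis(methoxymethoxy)-3-(3-methylbut-2-en-1-yl)phenyl]propane-1,3-diol (both C1 epimers) | OC(C[C@H](O)c1cc(OCOC)c(OCOC)c(C/C=C(\C)CCC=C(C)C)c1)c1c(F)cc(OCOC)c(CC=C(C)C)c1OCOC | intermediate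
20 | (2S,4RS)-2-{3-[(2E)-3,7-dimethylocta-2,6-dien-1-yl]-4,5-bis(methoxymethoxy)phenyl}-5,7-bis(methoxymethoxy)-6-(3-methylbut-2-en-1-yl)-3,4-dihydro-2H-chromen-4-ol (both C4 epimers) | OC1C[C@@H](c2cc(OCOC)c(OCOC)c(C/C=C(\C)CCC=C(C)C)c2)Oc2cc(OCOC)c(CC=C(C)C)c(OCOC)c21 | intermediate
21 | (2S)-2-{3-[(2E)-3,7-dimethylocta-2,6-dien-1-yl]-4,5-bis(methoxymethoxy)phenyl}-5,7-bis(methoxymethoxy)-6-(3-methylbut-2-en-1-yl)-2,3-dihydro-4H-chromen-4-one | O=C1C[C@@H](c2cc(OCOC)c(OCOC)c(C/C=C(\C)CCC=C(C)C)c2)Oc2cc(OCOC)c(CC=C(C)C)c(OCOC)c21 | intermediate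
22 | (2S)-2-{3-[(2E)-3,7-dimethylocta-2,6-dien-1-yl]-4,5-dihydroxyphenyl}-5,7-dihydroxy-6-(3-methylbut-2-en-1-yl)-2,3-dihydro-4H-chromen-4-one | CC(C)=CCC/C(C)=C/Cc1cc([C@@H]2CC(=O)c3c(cc(O)c(CC=C(C)C)c3O)O2)cc(O)c1O | target

**Step count and risks**

Total step count: 11. Longest linear sequence: 9 steps (1 → 2 → 5 → 8 → 16 → 18 → 19 → 20 → 21 → 22; steps 1, 2, 3, 6, 7, 8, 9, 10, 11).

Steps most likely to fail:

Step 9. The ring closure on a ring without a conjugating acceptor may be too slow, so that base-promoted migration of the prenyl and geranyl double bonds into conjugation, or intermolecular ether formation, overtakes it. The fallback changes the mechanism from addition–elimination to elimination–addition at low temperature and sets out from 19. Treatment with LiN(i-Pr)2 (excess) in THF at −78 °C should deprotonate both hydroxyls and the ring A C–H at C8, which lies between the fluorine and the C7 MOM ether (the same kind of site that is lithiated in step 3), to give the C8-lithiated dilithium dialkoxide F1. On warming towards 0 °C this loses lithium fluoride to give the ring A aryne F2 (C8≡C8a). The C2 alkoxide then adds to C8a in the 6-exo-dig mode, which is also the aryne carbon remote from the C7 oxygen and therefore the electronically preferred one, and gives the cyclised C8-aryllithium alkoxide F3. Water protonates F3, and the route is rejoined at 20.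

Step 5. Butyllithium may attack the masked aldehyde, the halogen–lithium exchange may stay incomplete, or the allylation may proceed with allylic transposition. The fallback sets out from 10 and replaces the organolithium chemistry by two palladium-catalysed couplings. Borylation with B2pin2, KOAc and PdCl2[1,1'-bis(diphenylphosphino)ferrocene] in dioxane at 80 °C, which tolerates the free aldehyde, should give 3-(4,4,5,5-tetramethyl-1,3,2-dioxaborolan-2-yl)-4,5-bis(methoxymethoxy)benzaldehyde F4. Allyl–aryl coupling of F4 with geranyl bromide 11 (Pd(PPh3)4, a complex of zerovalent palladium, K2CO3, THF/H2O, 60 °C) should form the bond at the less substituted allyl terminus, and the route is rejoined at 15.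

Step 11. Under Brønsted acid the freed phenols may add to the neighbouring prenyl and geranyl double bonds (chroman formation), or ring C may open and reclose with loss of configuration at C2. The fallback sets out from 21 and avoids any proton source in the cleavage step. TMSOTf with 2,2'-bipyridyl in CH2Cl2 at 0 °C should convert the four aryl MOM ethers by silyl transfer into the tetrakis(trimethylsilyl) ether of the target, F5. Neutral hydrolysis of F5 (H2O/THF, rt) then frees the phenols, and the route is rejoined at 22.

**Further compounds**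

F1 | step 9 | dilithium (1RS,3S)-1-[6-fluoro-5-lithio-2,4-bis(methoxymethoxy)-3-(3-methylbut-2-en-1-yl)phenyl]-3-{3-[(2E)-3,7-dimethylocta-2,6-dien-1-yl]-4,5-bis(methoxymethoxy)phenyl}propane-1,3-diolate | [Li]OC(C[C@H](O[Li])c1cc(OCOC)c(OCOC)c(C/C=C(\C)CCC=C(C)C)c1)c1c(F)c([Li])c(OCOC)c(CC=C(C)C)c1OCOC
F2 | step 9 | ring A aryne (C8≡C8a) dilithium dialkoxide derived from F1 | [Li]OC(C[C@H](O[Li])c1cc(OCOC)c(OCOC)c(C/C=C(\C)CCC=C(C)C)c1)C1=C(OCOC)C(CC=C(C)C)=C(OCOC)C#C1
F3 | step 9 | lithium (2S,4RS)-2-{3-[(2E)-3,7-dimethylocta-2,6-dien-1-yl]-4,5-bis(methoxymethoxy)phenyl}-8-lithio-5,7-bis(methoxymethoxy)-6-(3-methylbut-2-en-1-yl)-3,4-dihydro-2H-chromen-4-olate | [Li]OC1C[C@@H](c2cc(OCOC)c(OCOC)c(C/C=C(\C)CCC=C(C)C)c2)Oc2c([Li])c(OCOC)c(CC=C(C)C)c(OCOC)c21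
F4 | step 5 | 3-(4,4,5,5-tetramethyl-1,3,2-dioxaborolan-2-yl)-4,5-bis(methoxymethoxy)benzaldehyde | O=Cc1cc(OCOC)c(OCOC)c(B2OC(C)(C)C(C)(C)O2)c1
F5 | step 11 | (2S)-2-{3-[(2E)-3,7-dimethylocta-2,6-dien-1-yl]-4,5-bis(trimethylsilyloxy)phenyl}-6-(3-methylbut-2-en-1-yl)-5,7-bis(trimethylsilyloxy)-2,3-dihydro-4H-chromen-4-one | CC(C)=CCC/C(C)=C/Cc1cc([C@@H]2CC(=O)c3c(cc(O[Si](C)(C)C)c(CC=C(C)C)c3O[Si](C)(C)C)O2)cc(O[Si](C)(C)C)c1O[Si](C)(C)C
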